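**Plan**
1. Locants used here: ring O1–O2–C3(OMe)(C1′…C16′)–C4–C5–C6(H)(Cα–C1O2H). The target is 3R,6S, with OMe and the acetic acid arm cis (OMe axial, both carbon arms equatorial).
2. Retrosynthetic cuts: the C1 acid goes back to CH2OH. C5′–C6′ (sp–sp2) is cut as a Sonogashira coupling. O1–C6 is cut as the SN2 attack of a C3 methoxy-hydroperoxide on a C6 mesylate. C3–C4 is the strategic cut.
3. Enabling feature: C3 and C6 are 1,4-dioxygenated, so C3 and C4 are both acceptor carbons. C3, C4, C5, C6 and the oxygen on C6 (the dioxane ring less one oxygen) can form a five-membered ring. The whole C3 acyl unit is therefore parked as an ester on O–C6 of a 3-iodopropyl unit. C4 is reversed in polarity (C–I to C–Sm) and closes that ring onto C3. Opening of the hemiketal gives a 1,4 O→C acyl shift, which also frees O–C6 for activation.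
4. Forward order: C6 carbinol → iodo ester → five-membered ring (C3–C4) → mesylate → C3 methoxy-hydroperoxide → six-membered 1,2-dioxane (O1–C6) → enyne coupling → acid.
5. Stereochemistry: C6 comes from a reagent-controlled allylboration (R) and is inverted once in the SN2 ring closure (S). C3 comes from acid-catalysed equilibration in methanol, which funnels both epimers into the anomerically favoured 3R isomer.

Key step: step 8

Remark: the two C3 epimers of a 3-methoxy-1,2-dioxane are assumed to interconvert in acidic methanol, with the axial-OMe epimer the more stable; SmI2 (0.1 M in THF), Cp2Zr(H)Cl and (+)-Ipc2B(allyl) (1 M in pentane) are bought reagents.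

Step 1
Reactants: 1 hex-5-ynoic acid
Product: 3 6-(trimethylsilyl)hex-5-ynoic acid, via trimethylsilyl ester 2 (not isolated)
Conditions: n-BuLi (2.2 equiv), THF, −78 °C; TMSCl (2.5 equiv), −78 °C to rt; 1 M HCl
Reagents that add atoms: chlorotrimethylsilane C[Si](C)(C)Cl
Why: C-silylation of the lithium acetylide of the carboxylate dianion caps the acidic alkyne C–H ahead of the organosamarium step, and the O-silyl ester formed alongside is hydrolysed in the acidic work-up.

Step 2
Reactants: 4 propane-1,3-diol
Product: 5 3-[(tert-butyldiphenylsilyl)oxy]propan-1-ol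
Conditions: NaH (1.0 equiv), THF, 0 °C to rt; TBDPSCl (1.0 equiv)
Reagents that add atoms: tert-butyl(chloro)diphenylsilane CC(C)(C)[Si](Cl)(c1ccccc1)c1ccccc1
Why: O-silylation of the sparingly soluble monosodium alkoxide of a symmetrical diol should favour the mono-ether.

Step 3
Reactants: 5 3-[(tert-butyldiphenylsilyl)oxy]propan-1-ol
Product: 6 3-[(tert-butyldiphenylsilyl)oxy]propanal
Conditions: TEMPO (cat.), PhI(OAc)2 (1.1 equiv), CH2Cl2, rt
Reagents that add atoms: none
Why: The oxoammonium (TEMPO) oxidation stops at the aldehyde in the absence of water and leaves the silyl ether alone.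

Step 4
Reactants: 6 3-[(tert-butyldiphenylsilyl)oxy]propanal
Product: 8 (R)-1-[(tert-butyldiphenylsilyl)oxy]hex-5-en-3-ol, via homoallyl borinate 7 (not isolated)
Conditions: (+)-Ipc2B(allyl), Et2O, −78 °C; then 3 M NaOH, 30% H2O2, 0 °C to rt
Reagents that add atoms: (+)-B-allyldiisopinocampheylborane C=CCB([C@H]1C[C@H]2C[C@@H]([C@@H]1C)C2(C)C)[C@H]1C[C@H]2C[C@@H]([C@@H]1C)C2(C)C
Why: In the Brown allylboration the closed chair transition state and the isopinocampheyl groups derived from (−)-α-pinene should send the allyl group to the Re face of the aldehyde, which sets the future C6 carbinol centre as R.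

Step 5
Reactants: 8 (R)-1-[(tert-butyldiphenylsilyl)oxy]hex-5-en-3-ol
Product: 10 (R)-5-[(tert-butyldiphenylsilyl)oxy]pentane-1,3-diol, via secondary ozonide 9 (not isolated)
Conditions: O3, CH2Cl2, −78 °C; then NaBH4, MeOH, −78 °C to 0 °C
Reagents that add atoms: ozone [O-][O+]=O
Why: Ozonolysis with borohydride work-up shortens the allyl arm by one carbon to the 2-hydroxyethyl arm C5–C4 without touching the carbinol centre.

Step 6
Reactants: 10 (R)-5-[(tert-butyldiphenylsilyl)oxy]pentane-1,3-diol
Product: 11 (S)-1-[(tert-butyldiphenylsilyl)oxy]-5-iodopentan-3-ol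
Conditions: I2, PPh3, imidazole, CH2Cl2, 0 °C
Reagents that add atoms: iodine II
Why: The Appel-type iodination is much faster at the unhindered primary hydroxyl, so the secondary hydroxyl stays free (the descriptor changes only because the CIP priorities change).

Step 7
Reactants: 11 (S)-1-[(tert-butyldiphenylsilyl)oxy]-5-iodopentan-3-ol; 3 6-(trimethylsilyl)hex-5-ynoic acid
Product: 12 (S)-1-[(tert-butyldiphenylsilyl)oxy]-5-iodopentan-3-yl 6-(trimethylsilyl)hex-5-ynoate
Conditions: DCC, DMAP (cat.), CH2Cl2, 0 °C to rt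
Reagents that add atoms: none
Why: The Steglich esterification parks the complete C3 acyl unit on the C6 oxygen under neutral conditions, with retention because the C6–O bond is not involved.

Step 8
Reactants: 12 (S)-1-[(tert-butyldiphenylsilyl)oxy]-5-iodopentan-3-yl 6-(trimethylsilyl)hex-5-ynoate
Product: 15 (R)-1-[(tert-butyldiphenylsilyl)oxy]-3-hydroxy-11-(trimethylsilyl)undec-10-yn-6-one, via primary alkylsamarium 13 (not isolated), via cyclic samarium hemiketal 14 (not isolated)
Conditions: SmI2 (2.2 equiv), Fe(dbm)3 (2 mol %), THF, −30 °C to 0 °C; aq. NaHCO3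
Reagents that add atoms: none
Why: Two single-electron transfers from SmI2 convert the primary C4–I bond into a primary alkylsamarium(III), so that C4, an acceptor site in the natural polarity pattern of the 1,4-dioxygenated C3–C6 unit, becomes a donor. This carbanion equivalent adds to the ester carbonyl C3 held on the C6 oxygen in a 5-exo-trig closure and forms the C3–C4 bond within the ring O–C3–C4–C5–C6 (hemiketal 14); on aqueous work-up the hemiketal opens, so the net result should be a 1,4 O→C acyl shift to the γ-hydroxy ketone, which stands in ring–chain equilibrium with its lactol. The closest known reaction type is the SmI2-promoted intramolecular nucleophilic acyl substitution (intramolecular Barbier-type reaction) of 3-iodopropyl carboxylates to 4-hydroxy ketones. The only new stereocentre, the hemiketal carbon, is transient and uncontrolled, whereas C6 takes no part in bond breaking and keeps its spatial arrangement (R in 15). The step needs reduction of C–I alone and attack at one carbonyl only: under aprotic, HMPA-free conditions the primary iodide is the only reducible group (silyl ethers, the capped alkyne and the unactivated ester are inert, and the cap removes the alkyne proton that would quench the organosamarium), and the five-membered transition state makes the tethered ester the only electrophile within reach. The ketone stays masked as the hemiketal alkoxide until the quench, which together with the limit of about two equivalents of SmI2 should prevent ketyl formation and ketyl–alkyne cyclisation.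

Step 9
Reactants: 15 (R)-1-[(tert-butyldiphenylsilyl)oxy]-3-hydroxy-11-(trimethylsilyl)undec-10-yn-6-one
Product: 16 (R)-1-[(tert-butyldiphenylsilyl)oxy]-6-oxo-11-(trimethylsilyl)undec-10-yn-3-yl methanesulfonate
Conditions: MsCl, Et3N, CH2Cl2, −10 °C
Reagents that add atoms: methanesulfonyl chloride CS(=O)(=O)Cl
Why: O-sulfonylation of the open-chain hydroxy ketone takes place at oxygen, so the configuration is retained and C6 becomes an SN2 acceptor.

Step 10
Reactants: 16 (R)-1-[(tert-butyldiphenylsilyl)oxy]-6-oxo-11-(trimethylsilyl)undec-10-yn-3-yl methanesulfonate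
Product: 17 (3R)-1-[(tert-butyldiphenylsilyl)oxy]-6-hydroperoxy-6-methoxy-11-(trimethylsilyl)undec-10-yn-3-yl methanesulfonate (both epimers at the ketal carbon, ring C3)
Conditions: urea·H2O2, Sc(OTf)3 (cat.), MeOH, 0 °C to rt
Reagents that add atoms: urea–hydrogen peroxide OO.NC(N)=O; methanol CO
Why: Lewis-acid-catalysed peroxyketalisation of a ketone with H2O2 in methanol should give the α-methoxy hydroperoxide, and the lack of control at C3 does not matter because C3 is corrected in step 11.

Step 11
Reactants: 17 (3R)-1-[(tert-butyldiphenylsilyl)oxy]-6-hydroperoxy-6-methoxy-11-(trimethylsilyl)undec-10-yn-3-yl methanesulfonate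
Product: 19 (3R,6S)-6-{2-[(tert-butyldiphenylsilyl)oxy]ethyl}-3-methoxy-3-[5-(trimethylsilyl)pent-4-yn-1-yl]-1,2-dioxane, via C3-epimeric dioxanes 18 (not isolated)
Conditions: KOt-Bu (1.05 equiv), 18-crown-6, THF, 0 °C; then TsOH·H2O (0.3 equiv), MeOH, rt
Reagents that add atoms: none
Why: The intramolecular SN2 alkylation of the hydroperoxy-ketal anion (6-exo-tet) should displace the secondary mesylate with inversion and set C6 as S, and the following acid-catalysed acetal exchange passes both C3 epimers through one peroxycarbenium ion and should collect them in the isomer with axial OMe (anomeric effect) and equatorial carbon arms, which is 3R.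

Step 12
Reactants: 19 (3R,6S)-6-{2-[(tert-butyldiphenylsilyl)oxy]ethyl}-3-methoxy-3-[5-(trimethylsilyl)pent-4-yn-1-yl]-1,2-dioxane
Product: 20 (3R,6S)-6-(2-hydroxyethyl)-3-methoxy-3-(pent-4-yn-1-yl)-1,2-dioxane
Conditions: TBAF, AcOH, THF, 0 °C to rt
Reagents that add atoms: none
Why: Fluoride-induced desilylation removes the O-TBDPS and the C-TMS group in one operation, and the acetic acid buffer keeps the medium from deprotonating C6–H next to the O–O bond.

Step 13
Reactants: 21 8-bromooct-1-yne
Product: 23 (E)-8-bromo-1-iodooct-1-ene, via alkenylzirconocene 22 (not isolated)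
Conditions: Cp2Zr(H)Cl, CH2Cl2, rt; then I2, 0 °C
Reagents that add atoms: iodine II
Why: Hydrozirconation with the Schwartz reagent is a syn, terminus-selective addition and iodinolysis proceeds with retention, which fixes the E geometry while the primary bromide stays inert.

Step 14
Reactants: 23 (E)-8-bromo-1-iodooct-1-ene; 24 acetone N,N-dimethylhydrazone
Product: 26 (E)-11-iodoundec-10-en-2-one, via alkylated hydrazone 25 (not isolated)
Conditions: 24, n-BuLi, THF, −78 °C to 0 °C; 23, 0 °C to rt; then aq. oxalic acid, Et2O, rt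
Reagents that add atoms: water O
Why: Alkylation of the lithiated hydrazone (aza-enolate alkylation) by the primary bromide and mild acidic hydrolysis should deliver the methyl ketone and leave the alkenyl iodide untouched.

Step 15
Reactants: 20 (3R,6S)-6-(2-hydroxyethyl)-3-methoxy-3-(pent-4-yn-1-yl)-1,2-dioxane; 26 (E)-11-iodoundec-10-en-2-one
Product: 27 (3R,6S)-6-(2-hydroxyethyl)-3-methoxy-3-[(6E)-15-oxohexadec-6-en-4-yn-1-yl]-1,2-dioxane
Conditions: Pd(PPh3)4 (5 mol %), CuI (10 mol %), Et3N, THF, rt
Reagents that add atoms: none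
Why: The Sonogashira coupling joins the sp and sp2 carbons with retention of the E geometry under mild amine-base conditions that a dialkyl peroxyketal should tolerate.

Step 16
Reactants: 27 (3R,6S)-6-(2-hydroxyethyl)-3-methoxy-3-[(6E)-15-oxohexadec-6-en-4-yn-1-yl]-1,2-dioxane
Product: 28 [(3R,6S)-3-methoxy-3-[(6E)-15-oxohexadec-6-en-4-yn-1-yl]-1,2-dioxan-6-yl]acetic acid (target)
Conditions: TEMPO (cat.), PhI(OAc)2 (2.5 equiv), MeCN–pH 7 buffer, 0 °C to rt
Reagents that add atoms: water O
Why: The TEMPO/PhI(OAc)2 oxidation in aqueous medium takes the primary alcohol through the aldehyde hydrate to the acid at near-neutral pH and should leave the peroxyketal, the enyne and the ketone untouched.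

**Compound list**
1 | hex-5-ynoic acid | C#CCCCC(=O)O | starting material
2 | trimethylsilyl 6-(trimethylsilyl)hex-5-ynoate | C[Si](C)(C)C#CCCCC(=O)O[Si](C)(C)C | intermediate
3 | 6-(trimethylsilyl)hex-5-ynoic acid | C[Si](C)(C)C#CCCCC(=O)O | intermediate
4 | propane-1,3-diol | OCCCO | starting material
5 | 3-[(tert-butyldiphenylsilyl)oxy]propan-1-ol | OCCCO[Si](c1ccccc1)(c1ccccc1)C(C)(C)C | intermediate
6 | 3-[(tert-butyldiphenylsilyl)oxy]propanal | O=CCCO[Si](c1ccccc1)(c1ccccc1)C(C)(C)C | intermediate
7 | (R)-1-[(tert-butyldiphenylsilyl)oxy]hex-5-en-3-yl diisopinocampheylborinate | C=CC[C@H](CCO[Si](c1ccccc1)(c1ccccc1)C(C)(C)C)OB([C@H]1C[C@H]2C[C@@H]([C@@H]1C)C2(C)C)[C@H]1C[C@H]2C[C@@H]([C@@H]1C)C2(C)C | intermediate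
8 | (R)-1-[(tert-butyldiphenylsilyl)oxy]hex-5-en-3-ol | C=CC[C@H](CCO[Si](c1ccccc1)(c1ccccc1)C(C)(C)C)O | intermediate
9 | secondary ozonide (1,2,4-trioxolane) of 8, carbinol centre unchanged | C1OOC(C[C@H](CCO[Si](c2ccccc2)(c2ccccc2)C(C)(C)C)O)O1 | intermediate
10 | (R)-5-[(tert-butyldiphenylsilyl)oxy]pentane-1,3-diol | OCC[C@H](CCO[Si](c1ccccc1)(c1ccccc1)C(C)(C)C)O | intermediate
11 | (S)-1-[(tert-butyldiphenylsilyl)oxy]-5-iodopentan-3-ol | ICC[C@H](CCO[Si](c1ccccc1)(c1ccccc1)C(C)(C)C)O | intermediate
12 | (S)-1-[(tert-butyldiphenylsilyl)oxy]-5-iodopentan-3-yl 6-(trimethylsilyl)hex-5-ynoate | ICC[C@H](CCO[Si](c1ccccc1)(c1ccccc1)C(C)(C)C)OC(=O)CCCC#C[Si](C)(C)C | intermediate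
13 | primary alkylsamarium(III) diiodide from 12 | I[Sm](I)CC[C@H](CCO[Si](c1ccccc1)(c1ccccc1)C(C)(C)C)OC(=O)CCCC#C[Si](C)(C)C | intermediate
14 | cyclic samarium hemiketal (tetrahydrofuran ring O, C3, C4, C5, C6; C3 unassigned) | C[Si](C)(C)C#CCCCC1(O[Sm](I)I)CC[C@H](CCO[Si](c2ccccc2)(c2ccccc2)C(C)(C)C)O1 | intermediate
15 | (R)-1-[(tert-butyldiphenylsilyl)oxy]-3-hydroxy-11-(trimethylsilyl)undec-10-yn-6-one | C[Si](C)(C)C#CCCCC(=O)CC[C@H](CCO[Si](c1ccccc1)(c1ccccc1)C(C)(C)C)O | intermediate
16 | (R)-1-[(tert-butyldiphenylsilyl)oxy]-6-oxo-11-(trimethylsilyl)undec-10-yn-3-yl methanesulfonate | C[Si](C)(C)C#CCCCC(=O)CC[C@H](CCO[Si](c1ccccc1)(c1ccccc1)C(C)(C)C)OS(C)(=O)=O | intermediate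
17 | (3R)-1-[(tert-butyldiphenylsilyl)oxy]-6-hydroperoxy-6-methoxy-11-(trimethylsilyl)undec-10-yn-3-yl methanesulfonate, both ketal epimers | C[Si](C)(C)C#CCCCC(OC)(OO)CC[C@H](CCO[Si](c1ccccc1)(c1ccccc1)C(C)(C)C)OS(C)(=O)=O | intermediate
18 | (6S)-6-{2-[(tert-butyldiphenylsilyl)oxy]ethyl}-3-methoxy-3-[5-(trimethylsilyl)pent-4-yn-1-yl]-1,2-dioxane, both C3 epimers | COC1(CCCC#C[Si](C)(C)C)CC[C@@H](CCO[Si](c2ccccc2)(c2ccccc2)C(C)(C)C)OO1 | intermediate
19 | (3R,6S)-6-{2-[(tert-butyldiphenylsilyl)oxy]ethyl}-3-methoxy-3-[5-(trimethylsilyl)pent-4-yn-1-yl]-1,2-dioxane | CO[C@@]1(CCCC#C[Si](C)(C)C)CC[C@@H](CCO[Si](c2ccccc2)(c2ccccc2)C(C)(C)C)OO1 | intermediate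
20 | (3R,6S)-6-(2-hydroxyethyl)-3-methoxy-3-(pent-4-yn-1-yl)-1,2-dioxane | CO[C@@]1(CCCC#C)CC[C@@H](CCO)OO1 | intermediate
21 | 8-bromooct-1-yne | C#CCCCCCCBr | starting material
22 | (E)-(8-bromooct-1-en-1-yl)zirconocene chloride | BrCCCCCC/C=C/[Zr](Cl)(C1C=CC=C1)C1C=CC=C1 | intermediate
23 | (E)-8-bromo-1-iodooct-1-ene | BrCCCCCC/C=C/I | intermediate
24 | acetone N,N-dimethylhydrazone | CC(C)=NN(C)C | starting material
25 | (E)-11-iodoundec-10-en-2-one N,N-dimethylhydrazone | I/C=C/CCCCCCCC(C)=NN(C)C | intermediate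
26 | (E)-11-iodoundec-10-en-2-one | I/C=C/CCCCCCCC(C)=O | intermediate
27 | (3R,6S)-6-(2-hydroxyethyl)-3-methoxy-3-[(6E)-15-oxohexadec-6-en-4-yn-1-yl]-1,2-dioxane | CO[C@@]1(CCCC#C/C=C/CCCCCCCC(C)=O)CC[C@@H](CCO)OO1 | intermediate
28 | [(3R,6S)-3-methoxy-3-[(6E)-15-oxohexadec-6-en-4-yn-1-yl]-1,2-dioxan-6-yl]acetic acid | CO[C@@]1(CCCC#C/C=C/CCCCCCCC(C)=O)CC[C@@H](CC(=O)O)OO1 | target

**Step count**
- Total: 16 steps.
- Longest linear sequence: 13 steps (4 → 28 through steps 2–12, 15 and 16).

**Steps most likely to fail**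

1. Step 8 (key step).
   - What may go wrong: the alkylsamarium could be protonated before it reaches the carbonyl (simple loss of iodine). It could undergo 1,3-elimination, or the liberated ketone could take up further electrons.
   - Fallback (intermolecular acylation instead of the tethered shift): it sets out from 11 and 3. Alcohol 11 is silylated (TESCl, imidazole, CH2Cl2) to the triethylsilyl ether F1. Acid 3 is converted (MeNHOMe·HCl, EDC, Et3N) into the Weinreb amide F2. F1 undergoes iodine–lithium exchange (t-BuLi, Et2O–pentane, −78 °C) and the alkyllithium is acylated by F2 to the silyl-protected ketone F3. Selective removal of the TES group (PPTS, MeOH, 0 °C) comes back to the route at 15.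

2. Step 10.
   - What may go wrong: exchange at the ketone could run on to geminal bis-peroxidation or stay incomplete. A hemiketal oxygen could also displace the mesylate at C6 in a five-membered closure.
   - Fallback (carbonyl oxide trapping instead of ketone exchange): it sets out from 15. Wittig methylenation (Ph3P=CH2, excess, THF) gives the 1,1-disubstituted alkenol F4. Mesylation (MsCl, Et3N) gives the alkenyl mesylate F5. Ozonolysis of F5 in CH2Cl2–MeOH at −78 °C, stopped at consumption of the alkene, should place the carbonyl oxide on the more substituted carbon, where methanol traps it. This comes back to the route at 17.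

3. Step 11.
   - What may go wrong: β-elimination of the mesylate could compete with substitution. Base could also remove C6–H of the product and break the O–O bond (Kornblum–DeLaMare type fragmentation).
   - Fallback (reversed order, O1–C6 first and C3–O2 last): it sets out from 16. Ketalisation (HC(OMe)3, PPTS, MeOH) gives the dimethyl ketal mesylate F6. Intermolecular SN2 with 2-methoxyprop-2-yl hydroperoxide (CsOH·H2O, DMF, 0 °C) gives, with inversion, the doubly masked peroxide F7. TsOH in MeOH removes the 2-methoxypropyl group, and the freed hydroperoxide closes onto C3 by transketalisation under the same thermodynamic control. This comes back to the route at 19.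

**Further compounds**
F1 | step 8 | (S)-1-[(tert-butyldiphenylsilyl)oxy]-5-iodo-3-[(triethylsilyl)oxy]pentane | ICC[C@H](CCO[Si](c1ccccc1)(c1ccccc1)C(C)(C)C)O[Si](CC)(CC)CC
F2 | step 8 | N-methoxy-N-methyl-6-(trimethylsilyl)hex-5-ynamide | C[Si](C)(C)C#CCCCC(=O)N(C)OC
F3 | step 8 | (R)-1-[(tert-butyldiphenylsilyl)oxy]-3-[(triethylsilyl)oxy]-11-(trimethylsilyl)undec-10-yn-6-one | C[Si](C)(C)C#CCCCC(=O)CC[C@H](CCO[Si](c1ccccc1)(c1ccccc1)C(C)(C)C)O[Si](CC)(CC)CC
F4 | step 10 | (R)-1-[(tert-butyldiphenylsilyl)oxy]-6-methylidene-11-(trimethylsilyl)undec-10-yn-3-ol | C[Si](C)(C)C#CCCCC(=C)CC[C@H](CCO[Si](c1ccccc1)(c1ccccc1)C(C)(C)C)O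
F5 | step 10 | (R)-1-[(tert-butyldiphenylsilyl)oxy]-6-methylidene-11-(trimethylsilyl)undec-10-yn-3-yl methanesulfonate | C[Si](C)(C)C#CCCCC(=C)CC[C@H](CCO[Si](c1ccccc1)(c1ccccc1)C(C)(C)C)OS(C)(=O)=O
F6 | step 11 | (R)-1-[(tert-butyldiphenylsilyl)oxy]-6,6-dimethoxy-11-(trimethylsilyl)undec-10-yn-3-yl methanesulfonate | C[Si](C)(C)C#CCCCC(OC)(OC)CC[C@H](CCO[Si](c1ccccc1)(c1ccccc1)C(C)(C)C)OS(C)(=O)=O
F7 | step 11 | (S)-1-[(tert-butyldiphenylsilyl)oxy]-6,6-dimethoxy-3-[(2-methoxypropan-2-yl)peroxy]-11-(trimethylsilyl)undec-10-yne | C[Si](C)(C)C#CCCCC(OC)(OC)CC[C@@H](CCO[Si](c1ccccc1)(c1ccccc1)C(C)(C)C)OOC(C)(C)OC
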